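## Retrosynthetic overview

1. The target comes from a fully silylated 2-aryl-tetrahydrofuran by one fluoride step. That tetrahydrofuran is closed last, by cationic 5-exo etherification (THF O1–C2, the benzylic C7–O bond) of an acyclic (8R,8'R)-triol.
2. The triol comes (LiAlH4, Raney Ni) from a 3,4-trans-4,5-trans butyrolactone. Its benzylic CH2–C4(THF) bond (C7'–C8') and its C3(THF)–C2(THF) bond (C8–C7) are both made in one three-component operation: lithiated O-TIPS-vanillin dithiane, (5R)-5-(l-menthyloxy)furan-2(5H)-one and a complete arylglycerol β-aryl ether aldehyde.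
3. Enabling feature: THF C4 and C3 (C8', C8) are a vicinal CH–CH pair, each carrying an oxygenated one-carbon unit (ring C5H2–O = C9'; CH2OH = C9). The chain C9'–C8'–C8–C9 is therefore a latent 2(5H)-furanone with C8' as β-carbon and C8 as α-carbon; the benzylic CH2 is a dithiane-masked acyl anion and THF C2 is the carbonyl carbon of an aryl aldehyde.
4. Aldehyde fragment: the threo-(7''S,8''S) diad comes from an Evans syn-aldol of an (aryloxy)acetyl oxazolidinone (nitrile as latent CHO) with O-TIPS-vanillin; the 1,3-diol is tied as a di-tert-butylsilylene.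
5. Ring order: butenolide ring (made from furfural, opened after the key step), then the dioxasilinane (protecting ring), then the tetrahydrofuran. The dithiane, menthyl acetal, lactone oxidation level and all silyl groups are temporary.

Key step: step 11

Remark on the chemistry: lignan locants are used in the text. C7/C8/C9 are THF C2, THF C3 and its CH2OH; C7'/C8'/C9' are the benzylic CH2, THF C4 and THF C5; C7''/C8''/C9'' are the arylglycerol chain. The target is read as (7S,8R,8'R,7''S,8''S). Abbreviations in names: Ar = 3-methoxy-4-[(triisopropylsilyl)oxy]phenyl; Men = (1R,2S,5R)-2-isopropyl-5-methylcyclohexyl; Sil = (4S,5S)-2,2-di-tert-butyl-4-Ar-1,3,2-dioxasilinan-5-yl. The carbinol carbon C7 of compounds 21–24 is deliberately left undefined (both epimers are carried on).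

## Route

Step 1
Reactants: 1 vanillin
Product: 2 3-methoxy-4-[(triisopropylsilyl)oxy]benzaldehyde
Conditions: TIPSCl, imidazole, DMF, rt
Reagents that add atoms: triisopropylsilyl chloride, CC(C)[Si](Cl)(C(C)C)C(C)C
Why: Imidazole-promoted silylation of a phenol; the hindered TIPS ether is chosen to survive n-BuLi, hydride reagents and catalytic acid later on.

Step 2
Reactants: 2 3-methoxy-4-[(triisopropylsilyl)oxy]benzaldehyde
Product: 3 2-Ar-1,3-dithiane
Conditions: HS(CH2)3SH, BF3·OEt2 (cat.), CH2Cl2, 0 °C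
Reagents that add atoms: propane-1,3-dithiol, SCCCS
Why: Lewis-acid-catalysed dithioacetalisation of an aryl aldehyde, which turns the future benzylic CH2 into an acyl-anion equivalent (umpolung).

Step 3
Reactants: 4 furfural
Product: 5 5-hydroxyfuran-2(5H)-one (racemic)
Conditions: O2, rose bengal (cat.), visible light, MeOH, rt
Reagents that add atoms: oxygen, O=O
Why: Dye-sensitised singlet-oxygen photooxygenation of the furan ([4+2] addition, then solvolytic loss of the formyl carbon as methyl formate), a standard route to this hydroxybutenolide.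

Step 4
Reactants: 5 5-hydroxyfuran-2(5H)-one; 6 (−)-menthol
Product: 7 (5R)-5-(Men-oxy)furan-2(5H)-one
Conditions: CSA (cat.), toluene, reflux, Dean–Stark; crystallisation from petroleum ether (−20 °C), mother liquor re-equilibrated with CSA and recrystallised
Reagents that add atoms: none
Why: Acid-catalysed acetalisation of the pseudo-acid; the C5 acetal stereocentre is set by crystallisation-induced diastereomer enrichment, the (5R)-epimer of the l-menthyl series being the one expected to crystallise while acid epimerises the (5S)-epimer in solution.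

Step 5
Reactants: 8 (4R)-4-benzyl-1,3-oxazolidin-2-one; 9 bromoacetyl bromide
Product: 10 (4R)-4-benzyl-3-(bromoacetyl)-1,3-oxazolidin-2-one
Conditions: n-BuLi, THF, −78 °C; then 9, −78 → 0 °C
Reagents that add atoms: none
Why: N-acylation of the lithiated oxazolidinone at the acyl bromide, which is far more electrophilic than the alkyl bromide.

Step 6
Reactants: 10 (4R)-4-benzyl-3-(bromoacetyl)-1,3-oxazolidin-2-one; 11 4-hydroxy-3-methoxybenzonitrile
Product: 12 (4R)-4-benzyl-3-[(4-cyano-2-methoxyphenoxy)acetyl]-1,3-oxazolidin-2-one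
Conditions: K2CO3, acetone, rt
Reagents that add atoms: none
Why: Williamson ether synthesis (SN2 of the phenoxide at the activated α-bromo imide carbon); the aryl–O–C8'' bond is thus in place before any stereocentre exists.

Step 7
Reactants: 12 (4R)-4-benzyl-3-[(4-cyano-2-methoxyphenoxy)acetyl]-1,3-oxazolidin-2-one; 2 3-methoxy-4-[(triisopropylsilyl)oxy]benzaldehyde
Product: 14 (4R)-4-benzyl-3-[(2R,3S)-2-(4-cyano-2-methoxyphenoxy)-3-hydroxy-3-Ar-propanoyl]-1,3-oxazolidin-2-one, via boron enolate 13 (not isolated)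
Conditions: n-Bu2BOTf, i-Pr2NEt, CH2Cl2, 0 °C; then 2, −78 → 0 °C; pH 7 buffer/MeOH/H2O2, 0 °C
Reagents that add atoms: none
Why: Evans syn-aldol of a glycolate-type imide: the (Z)-boron enolate reacts through a Zimmerman–Traxler chair on the face opposite the benzyl group of the (R)-auxiliary, which should set both new centres as (2R,3S), i.e. the threo (7''S,8''S) relationship.

Step 8
Reactants: 14 (4R)-4-benzyl-3-[(2R,3S)-2-(4-cyano-2-methoxyphenoxy)-3-hydroxy-3-Ar-propanoyl]-1,3-oxazolidin-2-one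
Product: 15 4-{[(1S,2S)-1-Ar-1,3-dihydroxypropan-2-yl]oxy}-3-methoxybenzonitrile
Conditions: LiBH4, MeOH (1 equiv), THF, 0 °C
Reagents that add atoms: none
Why: Standard reductive cleavage of the N-acyl oxazolidinone to the primary alcohol; the aryl nitrile and aryl silyl ether are inert to LiBH4 and no stereocentre is touched.

Step 9
Reactants: 15 4-{[(1S,2S)-1-Ar-1,3-dihydroxypropan-2-yl]oxy}-3-methoxybenzonitrile
Product: 16 4-(Sil-oxy)-3-methoxybenzonitrile
Conditions: t-Bu2Si(OTf)2, 2,6-lutidine, CH2Cl2, 0 °C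
Reagents that add atoms: di-tert-butylsilyl bis(trifluoromethanesulfonate), CC(C)(C)[Si](OS(=O)(=O)C(F)(F)F)(OS(=O)(=O)C(F)(F)F)C(C)(C)C
Why: Silylene protection of a 1,3-diol as a six-membered dioxasilinane; it caps the second benzylic oxygen with silicon, so that this carbon should not ionise in step 14, and it leaves with the TIPS groups at the end.

Step 10
Reactants: 16 4-(Sil-oxy)-3-methoxybenzonitrile
Product: 18 4-(Sil-oxy)-3-methoxybenzaldehyde, via aluminium aldimide 17 (not isolated)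
Conditions: DIBAL-H, CH2Cl2, −78 °C; then aq. citric acid (10%), 0 °C
Reagents that add atoms: water, O
Why: Partial hydride reduction of an aryl nitrile stops at the N-aluminio aldimine, which is hydrolysed on work-up to the aldehyde (DIBAL nitrile-to-aldehyde reduction); silyl ethers are inert at −78 °C.

Step 11
Reactants: 3 2-Ar-1,3-dithiane; 7 (5R)-5-(Men-oxy)furan-2(5H)-one; 18 4-(Sil-oxy)-3-methoxybenzaldehyde
Product: 21 (3S,4R,5R)-3-{hydroxy[3-methoxy-4-(Sil-oxy)phenyl]methyl}-4-(2-Ar-1,3-dithian-2-yl)-5-(Men-oxy)dihydrofuran-2(3H)-one as carbinol epimers, via lithiated dithiane 19 (not isolated), via lactone lithium enolate 20 (not isolated)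
Conditions: 3, n-BuLi, THF, −78 → −30 °C; 7, −78 °C; then 18, −78 °C; AcOH quench at −78 °C
Reagents that add atoms: none
Why: The sulfur-stabilised benzylic carbanion 19 adds 1,4 to the β-carbon (C4) of butenolide 7, forming the benzylic C–C4 bond and the lactone enolate 20, which is trapped in the same flask at its α-carbon (C3) by aldehyde 18 in an aldol addition, so that all thirty skeletal carbons of the target are joined in one operation. The closest known reaction type is the tandem conjugate addition–aldol (or –alkylation) of 2-aryl-2-lithio-1,3-dithianes with 5-alkoxy-2(5H)-furanones used for dibenzylbutyrolactone lignans. No ring is closed; the lactone ring of 7 is carried as the latent C9'–C8'–C8–C9 unit. The new C4 stereocentre (C8' of the target) is set by attack anti to the C5 menthyloxy group, and the new C3 stereocentre (C8) by approach of the aldehyde anti to the bulky C4 dithianyl group, giving the 3,4-trans-4,5-trans lactone; the carbinol carbon is expected as an epimer mixture, which is of no consequence because it is ionised and reset in step 14. The step needs 1,4- over 1,2-regioselectivity, secured by the soft, hindered aryl-dithianyl anion, and π-facial selectivity, secured by the single acetal stereocentre of 7.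

Step 12
Reactants: 21 (3S,4R,5R)-3-{hydroxy[3-methoxy-4-(Sil-oxy)phenyl]methyl}-4-(2-Ar-1,3-dithian-2-yl)-5-(Men-oxy)dihydrofuran-2(3H)-one
Product: 22 (3S,4R,5R)-3-{hydroxy[3-methoxy-4-(Sil-oxy)phenyl]methyl}-4-(Ar-methyl)-5-(Men-oxy)dihydrofuran-2(3H)-one as carbinol epimers
Conditions: Raney Ni (W-2, acetone-deactivated), EtOH/THF, rt
Reagents that add atoms: none
Why: Raney-nickel hydrogenolysis of both C–S bonds (Mozingo-type desulfurisation) turns the dithioketal into the benzylic CH2; the deactivated catalyst at room temperature should spare the benzylic alcohol, the silyl ethers and the acetal.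

Step 13
Reactants: 22 (3S,4R,5R)-3-{hydroxy[3-methoxy-4-(Sil-oxy)phenyl]methyl}-4-(Ar-methyl)-5-(Men-oxy)dihydrofuran-2(3H)-one
Product: 23 (2R,3R)-2-{hydroxy[3-methoxy-4-(Sil-oxy)phenyl]methyl}-3-(Ar-methyl)butane-1,4-diol as carbinol epimers
Conditions: LiAlH4, THF, 0 °C → rt; Fieser work-up
Reagents that add atoms: none
Why: LiAlH4 reduces both the lactone carbonyl and the masked C9' aldehyde of the acylal-type 5-alkoxybutyrolactone to the 1,4-diol with release of menthol (a known reduction of menthyloxy lactones); no stereocentre is touched.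

Step 14
Reactants: 23 (2R,3R)-2-{hydroxy[3-methoxy-4-(Sil-oxy)phenyl]methyl}-3-(Ar-methyl)butane-1,4-diol
Product: 25 [(2S,3R,4R)-2-[3-methoxy-4-(Sil-oxy)phenyl]-4-(Ar-methyl)tetrahydrofuran-3-yl]methanol, via benzylic cation 24 (not isolated)
Conditions: CSA (10 mol%), CH2Cl2, 0 °C; Et3N quench
Reagents that add atoms: none
Why: Brønsted-acid ionisation of the free p-alkoxybenzylic alcohol and 5-exo capture of the cation by the C9' hydroxyl (dehydrative benzylic etherification of an aryl 1,4-diol) is reversible and should place the C2 aryl trans to the C3 hydroxymethyl group (7S) from either carbinol epimer, while the silicon-capped second benzylic oxygen is not expected to ionise and four-ring closure by the C9 hydroxyl is not competitive.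

Step 15
Reactants: 25 [(2S,3R,4R)-2-[3-methoxy-4-(Sil-oxy)phenyl]-4-(Ar-methyl)tetrahydrofuran-3-yl]methanol
Product: 26 (1S,2S)-1-(4-hydroxy-3-methoxyphenyl)-2-{4-[(2S,3R,4R)-4-(4-hydroxy-3-methoxybenzyl)-3-(hydroxymethyl)tetrahydrofuran-2-yl]-2-methoxyphenoxy}propane-1,3-diol (target)
Conditions: TBAF, AcOH, THF, 0 °C → rt
Reagents that add atoms: none
Why: Fluoride cleaves the two aryl TIPS ethers and the di-tert-butylsilylene in one operation; the acetic acid buffer avoids base- or acid-induced scrambling of the benzylic centres.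

## Compound list

1 | vanillin (4-hydroxy-3-methoxybenzaldehyde) | COc1cc(C=O)ccc1O | starting material
2 | 3-methoxy-4-[(triisopropylsilyl)oxy]benzaldehyde | COc1cc(C=O)ccc1O[Si](C(C)C)(C(C)C)C(C)C | intermediate
3 | 2-{3-methoxy-4-[(triisopropylsilyl)oxy]phenyl}-1,3-dithiane | COc1cc(C2SCCCS2)ccc1O[Si](C(C)C)(C(C)C)C(C)C | intermediate
4 | furfural (furan-2-carbaldehyde) | O=Cc1ccco1 | starting material
5 | 5-hydroxyfuran-2(5H)-one (racemic) | O=C1C=CC(O)O1 | intermediate
6 | (−)-menthol, (1R,2S,5R)-2-isopropyl-5-methylcyclohexan-1-ol | O[C@@H]1C[C@H](C)CC[C@H]1C(C)C | starting material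
7 | (5R)-5-{[(1R,2S,5R)-2-isopropyl-5-methylcyclohexyl]oxy}furan-2(5H)-one | O=C1C=C[C@H](O[C@@H]2C[C@H](C)CC[C@H]2C(C)C)O1 | intermediate
8 | (4R)-4-benzyl-1,3-oxazolidin-2-one | O=C1N[C@H](Cc2ccccc2)CO1 | starting material
9 | bromoacetyl bromide | BrCC(Br)=O | starting material
10 | (4R)-4-benzyl-3-(bromoacetyl)-1,3-oxazolidin-2-one | O=C1N(C(=O)CBr)[C@H](Cc2ccccc2)CO1 | intermediate
11 | 4-hydroxy-3-methoxybenzonitrile | COc1cc(C#N)ccc1O | starting material
12 | (4R)-4-benzyl-3-[(4-cyano-2-methoxyphenoxy)acetyl]-1,3-oxazolidin-2-one | O=C1N(C(=O)COc2ccc(C#N)cc2OC)[C@H](Cc3ccccc3)CO1 | intermediate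
13 | (Z)-di-n-butylboron enolate of 12 | CCCCB(CCCC)O/C(=C\Oc1ccc(C#N)cc1OC)N2C(=O)OC[C@H]2Cc3ccccc3 | intermediate
14 | (4R)-4-benzyl-3-[(2R,3S)-2-(4-cyano-2-methoxyphenoxy)-3-hydroxy-3-{3-methoxy-4-[(triisopropylsilyl)oxy]phenyl}propanoyl]-1,3-oxazolidin-2-one | O=C1N(C(=O)[C@H](Oc2ccc(C#N)cc2OC)[C@@H](O)c3ccc(O[Si](C(C)C)(C(C)C)C(C)C)c(OC)c3)[C@H](Cc4ccccc4)CO1 | intermediate
15 | 4-{[(1S,2S)-1,3-dihydroxy-1-{3-methoxy-4-[(triisopropylsilyl)oxy]phenyl}propan-2-yl]oxy}-3-methoxybenzonitrile | N#Cc1ccc(O[C@@H](CO)[C@@H](O)c2ccc(O[Si](C(C)C)(C(C)C)C(C)C)c(OC)c2)c(OC)c1 | intermediate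
16 | 4-{[(4S,5S)-2,2-di-tert-butyl-4-{3-methoxy-4-[(triisopropylsilyl)oxy]phenyl}-1,3,2-dioxasilinan-5-yl]oxy}-3-methoxybenzonitrile | N#Cc1ccc(O[C@H]2CO[Si](C(C)(C)C)(C(C)(C)C)O[C@H]2c3ccc(O[Si](C(C)C)(C(C)C)C(C)C)c(OC)c3)c(OC)c1 | intermediate
17 | N-(diisobutylalumanyl)aldimine of 18 | CC(C)C[Al](CC(C)C)N=Cc1ccc(O[C@H]2CO[Si](C(C)(C)C)(C(C)(C)C)O[C@H]2c3ccc(O[Si](C(C)C)(C(C)C)C(C)C)c(OC)c3)c(OC)c1 | intermediate
18 | 4-{[(4S,5S)-2,2-di-tert-butyl-4-{3-methoxy-4-[(triisopropylsilyl)oxy]phenyl}-1,3,2-dioxasilinan-5-yl]oxy}-3-methoxybenzaldehyde | O=Cc1ccc(O[C@H]2CO[Si](C(C)(C)C)(C(C)(C)C)O[C@H]2c3ccc(O[Si](C(C)C)(C(C)C)C(C)C)c(OC)c3)c(OC)c1 | intermediate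
19 | 2-lithio-2-{3-methoxy-4-[(triisopropylsilyl)oxy]phenyl}-1,3-dithiane | [Li]C1(SCCCS1)c2ccc(O[Si](C(C)C)(C(C)C)C(C)C)c(OC)c2 | intermediate
20 | lithium (4R,5R)-4-(2-Ar-1,3-dithian-2-yl)-5-(Men-oxy)-4,5-dihydrofuran-2-olate | [Li]OC1=C[C@@H](C2(SCCCS2)c3ccc(O[Si](C(C)C)(C(C)C)C(C)C)c(OC)c3)[C@H](O[C@@H]4C[C@H](C)CC[C@H]4C(C)C)O1 | intermediate
21 | (3S,4R,5R)-3-{hydroxy[3-methoxy-4-(Sil-oxy)phenyl]methyl}-4-(2-Ar-1,3-dithian-2-yl)-5-(Men-oxy)dihydrofuran-2(3H)-one, both carbinol epimers | O=C1O[C@@H](O[C@@H]2C[C@H](C)CC[C@H]2C(C)C)[C@H](C3(SCCCS3)c4ccc(O[Si](C(C)C)(C(C)C)C(C)C)c(OC)c4)[C@H]1C(O)c5ccc(O[C@H]6CO[Si](C(C)(C)C)(C(C)(C)C)O[C@H]6c7ccc(O[Si](C(C)C)(C(C)C)C(C)C)c(OC)c7)c(OC)c5 | intermediate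
22 | (3S,4R,5R)-3-{hydroxy[3-methoxy-4-(Sil-oxy)phenyl]methyl}-4-{3-methoxy-4-[(triisopropylsilyl)oxy]benzyl}-5-(Men-oxy)dihydrofuran-2(3H)-one, both carbinol epimers | O=C1O[C@@H](O[C@@H]2C[C@H](C)CC[C@H]2C(C)C)[C@H](Cc3ccc(O[Si](C(C)C)(C(C)C)C(C)C)c(OC)c3)[C@H]1C(O)c4ccc(O[C@H]5CO[Si](C(C)(C)C)(C(C)(C)C)O[C@H]5c6ccc(O[Si](C(C)C)(C(C)C)C(C)C)c(OC)c6)c(OC)c4 | intermediate
23 | (2R,3R)-2-{hydroxy[3-methoxy-4-(Sil-oxy)phenyl]methyl}-3-{3-methoxy-4-[(triisopropylsilyl)oxy]benzyl}butane-1,4-diol, both carbinol epimers | OC[C@H](Cc1ccc(O[Si](C(C)C)(C(C)C)C(C)C)c(OC)c1)[C@H](CO)C(O)c2ccc(O[C@H]3CO[Si](C(C)(C)C)(C(C)(C)C)O[C@H]3c4ccc(O[Si](C(C)C)(C(C)C)C(C)C)c(OC)c4)c(OC)c2 | intermediate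
24 | benzylic (C7) cation derived from 23 | OC[C@H](Cc1ccc(O[Si](C(C)C)(C(C)C)C(C)C)c(OC)c1)[C@H](CO)[CH+]c2ccc(O[C@H]3CO[Si](C(C)(C)C)(C(C)(C)C)O[C@H]3c4ccc(O[Si](C(C)C)(C(C)C)C(C)C)c(OC)c4)c(OC)c2 | intermediate
25 | [(2S,3R,4R)-2-[3-methoxy-4-(Sil-oxy)phenyl]-4-{3-methoxy-4-[(triisopropylsilyl)oxy]benzyl}tetrahydrofuran-3-yl]methanol | COc1cc(C[C@H]2CO[C@H](c3ccc(O[C@H]4CO[Si](C(C)(C)C)(C(C)(C)C)O[C@H]4c5ccc(O[Si](C(C)C)(C(C)C)C(C)C)c(OC)c5)c(OC)c3)[C@H]2CO)ccc1O[Si](C(C)C)(C(C)C)C(C)C | intermediate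
26 | (1S,2S)-1-(4-hydroxy-3-methoxyphenyl)-2-{4-[(2S,3R,4R)-4-(4-hydroxy-3-methoxybenzyl)-3-(hydroxymethyl)tetrahydrofuran-2-yl]-2-methoxyphenoxy}propane-1,3-diol | COc1cc(C[C@H]2CO[C@H](c3ccc(O[C@@H](CO)[C@@H](O)c4ccc(O)c(OC)c4)c(OC)c3)[C@H]2CO)ccc1O | target

## Step count and risks

Total step count: 15. Longest linear sequence: 11 steps (steps 5–15, from 8 and 9).

Steps most likely to fail:

Step 11. The hindered enolate 20 may not capture the bulky aldehyde (proton transfer, or retro-aldol on warming), or 19 may add 1,2 to the lactone carbonyl. The fallback sets out from 3 and 7 and comes back at 22. The conjugate addition is run alone and quenched with acid to give the dithianyl lactone F1. Raney nickel removes the sulfur at this stage, where no benzylic alcohol is present, to give the benzyl lactone F2. The lithium enolate of F2 (LDA, THF, −78 °C), no longer encumbered by the dithiane, is then added to 18 anti to the C4 benzyl group (aldol of a β-benzyl-γ-butyrolactone enolate) to give 22 directly, so that step 12 is bypassed as well.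

Step 14. Chemoselectivity of the ionisation may be lost: the C7 cation may be captured by the electron-rich benzyl ring (aryltetralin formation), the second benzylic centre may ionise and epimerise, or the 2,3-trans preference may be poor. The fallback sets out from 3 and 7 and comes back at 26; it attaches the arylglycerol unit only after the ring is closed. The key step is repeated with commercial vanillin acetate (4-formyl-2-methoxyphenyl acetate, COc1cc(C=O)ccc1OC(C)=O) in place of 18 to give the adduct F3, and Raney nickel gives the lactone F4. LiAlH4 reduces the lactone acetal and cleaves the acetate to give the phenolic tetraol F5. Its acid-catalysed closure now involves a single benzylic alcohol para to a free phenol, a closure type well established for p-hydroxybenzylic 1,4-diols, and should give the mono-TIPS tetrahydrofuran F6. Phenol-selective alkylation of F6 with 10 (K2CO3, acetone) gives the imide F7. Evans aldol of F7 with 2 (excess n-Bu2BOTf, which masks the primary hydroxyl as its borinate) gives the adduct F8; LiBH4 gives the bis-TIPS ether F9, and TBAF gives 26.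

Step 12. The free, electron-rich benzylic hydroxyl may be hydrogenolysed on nickel, or desulfurisation may stall through catalyst deactivation. The fallback sets out from 21 and comes back at 25; the order is changed so that nickel never meets a free benzylic alcohol. LiAlH4 reduction of 21 gives the dithiane triol F10. Acid-catalysed closure as in step 14 gives the dithiane-bearing tetrahydrofuran F11, in which the benzylic oxygens are present only as ethers. Desulfurisation of F11 (Raney Ni or NiCl2/NaBH4) then gives 25.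

Further compounds
F1 | step 11 | (4R,5R)-4-(2-Ar-1,3-dithian-2-yl)-5-(Men-oxy)dihydrofuran-2(3H)-one | O=C1C[C@@H](C2(SCCCS2)c3ccc(O[Si](C(C)C)(C(C)C)C(C)C)c(OC)c3)[C@H](O[C@@H]4C[C@H](C)CC[C@H]4C(C)C)O1
F2 | step 11 | (4R,5R)-4-{3-methoxy-4-[(triisopropylsilyl)oxy]benzyl}-5-(Men-oxy)dihydrofuran-2(3H)-one | O=C1C[C@@H](Cc2ccc(O[Si](C(C)C)(C(C)C)C(C)C)c(OC)c2)[C@H](O[C@@H]3C[C@H](C)CC[C@H]3C(C)C)O1
F3 | step 14 | (3S,4R,5R)-3-[(4-acetoxy-3-methoxyphenyl)(hydroxy)methyl]-4-(2-Ar-1,3-dithian-2-yl)-5-(Men-oxy)dihydrofuran-2(3H)-one, both carbinol epimers | O=C1O[C@@H](O[C@@H]2C[C@H](C)CC[C@H]2C(C)C)[C@H](C3(SCCCS3)c4ccc(O[Si](C(C)C)(C(C)C)C(C)C)c(OC)c4)[C@H]1C(O)c5ccc(OC(C)=O)c(OC)c5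
F4 | step 14 | (3S,4R,5R)-3-[(4-acetoxy-3-methoxyphenyl)(hydroxy)methyl]-4-{3-methoxy-4-[(triisopropylsilyl)oxy]benzyl}-5-(Men-oxy)dihydrofuran-2(3H)-one, both carbinol epimers | O=C1O[C@@H](O[C@@H]2C[C@H](C)CC[C@H]2C(C)C)[C@H](Cc3ccc(O[Si](C(C)C)(C(C)C)C(C)C)c(OC)c3)[C@H]1C(O)c4ccc(OC(C)=O)c(OC)c4
F5 | step 14 | (2R,3R)-2-[hydroxy(4-hydroxy-3-methoxyphenyl)methyl]-3-{3-methoxy-4-[(triisopropylsilyl)oxy]benzyl}butane-1,4-diol, both carbinol epimers | OC[C@H](Cc1ccc(O[Si](C(C)C)(C(C)C)C(C)C)c(OC)c1)[C@H](CO)C(O)c2ccc(O)c(OC)c2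
F6 | step 14 | 4-[(2S,3R,4R)-3-(hydroxymethyl)-4-{3-methoxy-4-[(triisopropylsilyl)oxy]benzyl}tetrahydrofuran-2-yl]-2-methoxyphenol | COc1cc(C[C@H]2CO[C@H](c3ccc(O)c(OC)c3)[C@H]2CO)ccc1O[Si](C(C)C)(C(C)C)C(C)C
F7 | step 14 | (4R)-4-benzyl-3-[(4-{(2S,3R,4R)-3-(hydroxymethyl)-4-[3-methoxy-4-(triisopropylsilyloxy)benzyl]tetrahydrofuran-2-yl}-2-methoxyphenoxy)acetyl]-1,3-oxazolidin-2-one | COc1cc(C[C@H]2CO[C@H](c3ccc(OCC(=O)N4C(=O)OC[C@H]4Cc5ccccc5)c(OC)c3)[C@H]2CO)ccc1O[Si](C(C)C)(C(C)C)C(C)C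
F8 | step 14 | (2R,3S)-syn-aldol adduct of F7 with 2, N-acyl (4R)-4-benzyloxazolidin-2-one | COc1cc(C[C@H]2CO[C@H](c3ccc(O[C@H]([C@@H](O)c4ccc(O[Si](C(C)C)(C(C)C)C(C)C)c(OC)c4)C(=O)N5C(=O)OC[C@H]5Cc6ccccc6)c(OC)c3)[C@H]2CO)ccc1O[Si](C(C)C)(C(C)C)C(C)C
F9 | step 14 | bis(triisopropylsilyl) ether of 26 at both phenolic oxygens | COc1cc(C[C@H]2CO[C@H](c3ccc(O[C@@H](CO)[C@@H](O)c4ccc(O[Si](C(C)C)(C(C)C)C(C)C)c(OC)c4)c(OC)c3)[C@H]2CO)ccc1O[Si](C(C)C)(C(C)C)C(C)C
F10 | step 12 | (2R,3R)-2-{hydroxy[3-methoxy-4-(Sil-oxy)phenyl]methyl}-3-(2-Ar-1,3-dithian-2-yl)butane-1,4-diol, both carbinol epimers | OC[C@H](C1(SCCCS1)c2ccc(O[Si](C(C)C)(C(C)C)C(C)C)c(OC)c2)[C@H](CO)C(O)c3ccc(O[C@H]4CO[Si](C(C)(C)C)(C(C)(C)C)O[C@H]4c5ccc(O[Si](C(C)C)(C(C)C)C(C)C)c(OC)c5)c(OC)c3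
F11 | step 12 | [(2S,3R,4R)-2-[3-methoxy-4-(Sil-oxy)phenyl]-4-(2-Ar-1,3-dithian-2-yl)tetrahydrofuran-3-yl]methanol | COc1cc(C6(SCCCS6)[C@H]2CO[C@H](c3ccc(O[C@H]4CO[Si](C(C)(C)C)(C(C)(C)C)O[C@H]4c5ccc(O[Si](C(C)C)(C(C)C)C(C)C)c(OC)c5)c(OC)c3)[C@H]2CO)ccc1O[Si](C(C)C)(C(C)C)C(C)C
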